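Remark: coumarin numbering (O1, C2 to C8a) is used for both halves. Unit A is the half linked through its O6, unit B the half linked through its C5. Esculetin (6,7-dihydroxycoumarin) is taken as a commercial starting material, and the potentials and pH values are design values to be fixed by a preliminary cyclic voltammogram.

## Structural features

The target (C18H10O8, no stereocentre) consists of two coumarin (2H-chromen-2-one) bicycles joined by a single oxygen atom that bridges C6 of unit A and C5 of unit B. Unit A is a 6-aryloxy-7-hydroxycoumarin and unit B a 5-aryloxy-6,7-dihydroxycoumarin, so the molecule is formally two molecules of esculetin minus H2, joined unsymmetrically. The benzo ring of unit B carries oxygen at C5, C6, C7 and C8a and carbon at C4a, which leaves C8 as its only CH, and the bridging oxygen sits between the ring-fusion carbon C4a (peri to H4) and the C6 hydroxyl. The fragile groups are the free catechol of unit B (oxidised by air in base), the two unsaturated lactones (opened by hydroxide, reduced by hydrogenation, attacked by organometallic reagents) and the electron-rich C8 positions. The real difficulty is the diaryl ether: both partners are electron-rich, the carbon terminus is doubly ortho-substituted, and the two halves are chemically the same, so the synthesis must choose O6 over the more acidic O7 in unit A and C5 over C8 in unit B. The feature that the key step exploits is the C6/C7 catechol of unit B itself: two-electron oxidation turns the benzo ring of B into a 6,7-ortho-quinone in which C5 is an electrophilic carbon, so the two hydroxyls that the target keeps serve as the activating group and unit B needs no halogen, metal or protecting group. In one sentence, the route is an anodic oxidation of unprotected esculetin in the presence of a 7-O-protected esculetin whose free 6-OH captures the electrogenerated quinone at C5.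

## Logic of the disconnections

6 ⇒ 5. The O7–CH2 bond of the 4-methoxybenzyl ether on unit A is cut. O7 of the nucleophilic half is the one oxygen that must not take part in the coupling, and this is the only protecting-group operation of the route. The cut gives no skeletal simplification, but it lets two otherwise identical halves be told apart. The forward step must cleave a benzylic C–O bond without touching the diaryl ether, the two lactones or the catechol, and it must trap the benzylic cation before it alkylates C8. Hydrogenolysis is avoided because of the C3=C4 bonds, which is why an acid-labile group was chosen.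

5 ⇒ 1 + 2 (key disconnection). The C5–O bond between unit B and the bridging oxygen is cut. In the forward sense 1 is oxidised at the anode to quinone 3, the free 6-OH of 2 adds to C5 of 3 to give keto adduct 4, and enolisation of 4 gives 5. The bond is cut where oxidation of the catechol of 1 creates an electrophilic carbon, so both halves come from the same commercial compound and the hardest bond is made with all oxygen functions already in place. The gain is from a tri-ortho-substituted bis-coumarin ether to two monomers, one of them unprotected. The demands are that 1 is oxidised and 2 is not, that O6 and not O7 or a ring carbon of 2 attacks, that C5 and not C8 of 3 is attacked, and that 2 and not a second molecule of 1 captures 3.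

2 ⇒ 1. The O7–CH2 bond is cut again, now in the direction of its formation. The two hydroxyls of 1 differ in acidity because only O7 is conjugated with the lactone carbonyl, so a weak base and one equivalent of a benzylic chloride should alkylate O7 alone. The demand on the forward step is mono-alkylation at O7 without alkylation at O6.

## Other disconnections considered

Alternative 1: the first plan that comes to mind cuts the same C5–O bond between two preformed, fully protected coumarins, with C5 of unit B as an aryl halide. The forward key step is a copper-catalysed Ullmann etherification of 2 with 5-bromo-6,7-dimethoxy-2H-chromen-2-one A1 to give the protected ether A2, followed by Lewis-acid cleavage of all ethers. The chosen plan is preferred on three grounds. Halogenation of a 6,7-dialkoxycoumarin is expected at C3 or C8 before C5, so A1 needs a detour through a free 6-hydroxy compound. The bromide is electron-rich and flanked by C4a and an alkoxy group while the phenol is ortho-substituted, a combination for which Ullmann etherification should be slow at temperatures where basic salts begin to open the lactones. All five oxygens need protection and the sequence needs five steps or more, against three steps and one protecting group.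

Alternative 2: the benzo ring of unit B is introduced as a para-benzoquinone, using the para relation of the C6 and C8a oxygens. The cuts are the C5–O bond and the pyranone bonds C4a–C4 and O1–C2 of unit B. In the forward sense 2 displaces bromide from 2-bromo-6-methoxy-1,4-benzoquinone A3 by addition–elimination to give aryloxyquinone A4. Reduction then gives hydroquinone A5, and the pyranone is annulated with a propiolic ester or by Pechmann condensation before the ethers are cleaved. The ether bond is easy to form this way, but in A5 the two CH positions ortho to the hydroxyl that becomes O1 differ only in being para to OMe or para to OAr. Nothing in the substrate therefore secures annulation at the future C4a. The acid needed for the annulation also threatens the 4-methoxybenzyl ether, and the sequence runs to six or seven steps.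

Alternative 3: the benzo ring of unit B is built from a four-membered ring by cutting C5–C6 and C4a–C8a. C6, C7, C8 and C8a come from a 3-alkoxycyclobutene-1,2-dione, and C5–C4a come from an enol ether that already carries the aryloxy group. The forward key step is addition of an α-lithiated aryl vinyl ether to the ketone carbonyl of the dione to give cyclobutenone A6. Thermal four-electron ring opening to a dienylketene and six-electron ring closure then give the aryloxy hydroquinone A7. This is attractive because the C5–O bond is made as a simple vinyl ether before the ring exists. It is not preferred for three reasons. A lactone cannot survive the organolithium step, so unit A must be carried as a dimethoxyphenyl group and both pyranones must be annulated late, with the same open site selectivity on A7 as in alternative 2. α-Lithiation of an aryl vinyl ether competes with ortho-lithiation of the aryl ring. The sequence would need nine steps or more.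

Key step: step 2

## Route

Step 1
Reactants: 1 esculetin (6,7-dihydroxy-2H-chromen-2-one)
Product: 2 6-hydroxy-7-[(4-methoxyphenyl)methoxy]-2H-chromen-2-one
Conditions: 4-methoxybenzyl chloride (1.05 equiv), NaHCO3 (1.5 equiv), DMF, 40 °C, N2
Reagents that add atoms: 4-methoxybenzyl chloride, COc1ccc(CCl)cc1
Why: Williamson etherification under bicarbonate control: the 7-OH is a vinylogous carboxylic acid (its anion is delocalised through C4a and the C3=C4 bond into the lactone carbonyl) and should be the only hydroxyl that NaHCO3 ionises, whereas the 6-OH, meta to C4a, stays protonated. The same acidity difference underlies the para-selective mono-alkylation of 3,4-dihydroxybenzaldehyde with bicarbonate in DMF.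

Step 2
Reactants: 1 esculetin (6,7-dihydroxy-2H-chromen-2-one); 2 6-hydroxy-7-[(4-methoxyphenyl)methoxy]-2H-chromen-2-one
Product: 5 6,7-dihydroxy-5-({7-[(4-methoxyphenyl)methoxy]-2-oxo-2H-chromen-6-yl}oxy)-2H-chromen-2-one, via esculetin ortho-quinone 3 (not isolated), via 5H-keto adduct 4 (not isolated)
Conditions: graphite-felt anode, Pt cathode, divided cell, controlled potential on the first anodic wave of 1 (about +0.3 V vs Ag/AgCl expected), 2 (3 equiv) in the anolyte, 1 added over 4 h, NaH2PO4/Na2HPO4 buffer (0.2 M, pH 7.5)/MeCN 1:1, N2, 10 °C, about 2.1 F per mol of 1; then acidic work-up (pH 4)
Reagents that add atoms: none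
Why: Proposed new method: anodic two-electron, two-proton oxidation of the catechol of 1 gives ortho-quinone 3 at a potential at which the monophenol 2 (a guaiacol-type ether on an electron-poor pyranone) should not yet be oxidised, so only unit B is turned into an electrophile. The phenoxide of 2 then adds through O6 to C5 of 3 in a 1,6-oxa-Michael addition: C5 is the terminus of the dienone C7(=O)–C8=C8a–C4a=C5 and is also linked through C4a–C4=C3 to the lactone carbonyl, whereas C8 is the electron-rich α-carbon of the vinylogous ester O1–C8a=C8–C7=O, and the usual β-positions C4a and C8a are ring-fusion carbons that cannot rearomatise. Enolisation of keto adduct 4 restores the aromatic catechol and makes the addition irreversible, and the sp3 C5 of 4 is transient, so no stereocentre is formed and no ring is closed. The closest known reaction types are the capture of anodically generated ortho-quinones by alcohols, thiols, sulfinates and carbon acids (electron transfer followed by a chemical step) and the attack of thiols at the corresponding ring position of caffeoyl ortho-quinones; a phenol oxygen as the nucleophile on a coumarin-6,7-dione is the untested element. The step needs O6 over O7 of the nucleophile, which the 4-methoxybenzyl group on O7 secures, and oxygen over carbon attack, which is favoured because the only free ortho carbon of 2 (C5) is peri-hindered and the para carbon C8a is blocked. It needs C5 over C8 of 3, which rests on the electronic bias described above, and cross- over homo-coupling, which the excess of 2 and the slow feed of 1 should secure because little free 1 is present when 3 is formed. Generation at the anode keeps the unstable quinone 3 at a low steady concentration in front of a large excess of the nucleophile, which a stoichiometric oxidant cannot do. Product 5 carries an inductively withdrawing aryloxy group next to a hydroxyl and has C5 blocked, so it should be no easier to oxidise than 1, and its own quinone would offer only the deactivated C8.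

Step 3
Reactants: 5 6,7-dihydroxy-5-({7-[(4-methoxyphenyl)methoxy]-2-oxo-2H-chromen-6-yl}oxy)-2H-chromen-2-one
Product: 6 6,7-dihydroxy-5-[(7-hydroxy-2-oxo-2H-chromen-6-yl)oxy]-2H-chromen-2-one (CNP0197949.0)
Conditions: TFA/CH2Cl2 1:4, anisole (20 equiv), 0 °C to rt
Reagents that add atoms: none
Why: Acidolysis of an aryl 4-methoxybenzyl ether (ionisation of the benzylic C–O bond) with anisole as cation trap by Friedel–Crafts benzylation. The lactones, the diaryl ether and the catechol are inert to trifluoroacetic acid at room temperature, and no reducing conditions touch the C3=C4 bonds.

## Compound list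

1 | esculetin (6,7-dihydroxy-2H-chromen-2-one) | O=c1ccc2cc(O)c(O)cc2o1 | starting material
2 | 6-hydroxy-7-[(4-methoxyphenyl)methoxy]-2H-chromen-2-one | O=c1ccc2cc(O)c(OCc3ccc(OC)cc3)cc2o1 | intermediate
3 | 2H-chromene-2,6,7-trione (esculetin ortho-quinone) | O=C1C=CC2=CC(=O)C(=O)C=C2O1 | intermediate (not isolated)
4 | rac-7-hydroxy-5-({7-[(4-methoxyphenyl)methoxy]-2-oxo-2H-chromen-6-yl}oxy)-5H-chromene-2,6-dione (keto adduct, transient sp3 C5) | O=C1C=CC2=C(O1)C=C(O)C(=O)C2Oc1cc2ccc(=O)oc2cc1OCc1ccc(OC)cc1 | intermediate (not isolated)
5 | 6,7-dihydroxy-5-({7-[(4-methoxyphenyl)methoxy]-2-oxo-2H-chromen-6-yl}oxy)-2H-chromen-2-one | O=c1ccc2c(Oc3cc4ccc(=O)oc4cc3OCc3ccc(OC)cc3)c(O)c(O)cc2o1 | intermediate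
6 | 6,7-dihydroxy-5-[(7-hydroxy-2-oxo-2H-chromen-6-yl)oxy]-2H-chromen-2-one (CNP0197949.0) | O=c1ccc2cc(Oc3c(O)c(O)cc4oc(=O)ccc34)c(O)cc2o1 | target

## Step count and least certain steps

Total step count: 3. Longest linear sequence: 3 steps (1 → 2 → 5 → 6); 1 enters a second time in step 2.

**Step 2 (key step, proposed new method).** Several processes may divert the quinone:
- carbon–carbon coupling through C5 or C8 of the nucleophile instead of ether formation;
- attack at C8 instead of C5 of the quinone;
- homo-coupling, in which unoxidised 1 captures the quinone through its more acidic O7;
- hydration and oligomerisation of the quinone in the aqueous buffer;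
- further oxidation of the product catechol followed by a second addition.

These are likely because phenoxide addition through oxygen is reversible until the adduct enolises, whereas carbon–carbon adducts form irreversibly. The fallback uses known chemistry, sets out from 2 and returns at 6. Bromination of 2 ortho to its free hydroxyl (NBS, MeCN, 0 °C) should give 5-bromo-6-hydroxy-7-[(4-methoxyphenyl)methoxy]-2H-chromen-2-one F1. Alkylation of the remaining hydroxyl (4-methoxybenzyl chloride, K2CO3, DMF) should give 5-bromo-6,7-bis[(4-methoxyphenyl)methoxy]-2H-chromen-2-one F2. Ullmann etherification of F2 with a second portion of 2 (CuI, picolinic acid, K3PO4, DMSO, 90 °C) should give 6,7-bis[(4-methoxyphenyl)methoxy]-5-({7-[(4-methoxyphenyl)methoxy]-2-oxo-2H-chromen-6-yl}oxy)-2H-chromen-2-one F3. The conditions of step 3 then remove all three arylmethyl groups and give 6.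

**Step 1.** Alkylation at O6 or at both oxygens may compete, because proton exchange between the two mono-anions is fast and the less stabilised O6 anion is the better nucleophile. The fallback sets out from 1 and returns at 2, and fixes the position of the protecting group by the order of events. Double deprotonation of 1 (NaH, 2.2 equiv, DMSO) and one equivalent of allyl bromide, which the more basic O6 anion of the dianion should take, would give 7-hydroxy-6-(prop-2-en-1-yloxy)-2H-chromen-2-one F4. Alkylation of O7 (4-methoxybenzyl chloride, K2CO3, DMF) would give 7-[(4-methoxyphenyl)methoxy]-6-(prop-2-en-1-yloxy)-2H-chromen-2-one F5. Deallylation with Pd(PPh3)4 (zerovalent palladium) and morpholine in THF then gives 2.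

**Step 3.** Re-alkylation of the electron-rich C8 positions of the product by the 4-methoxybenzyl cation may compete with capture by anisole, because the product is itself an activated arene. The fallback sets out from 1 and returns at 6, and replaces the cation-forming cleavage by one that never forms a free benzylic cation. Selective O7 methylation of 1 (MeI, NaHCO3, DMF) would give 6-hydroxy-7-methoxy-2H-chromen-2-one F6. F6 takes the place of 2 in the anodic coupling of step 2 and would give 6,7-dihydroxy-5-[(7-methoxy-2-oxo-2H-chromen-6-yl)oxy]-2H-chromen-2-one F7. BBr3 in CH2Cl2 (−78 °C to rt) then cleaves the methyl ether by bromide attack at the methyl carbon and gives 6.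

## Further compounds

F1 | step 2 | 5-bromo-6-hydroxy-7-[(4-methoxyphenyl)methoxy]-2H-chromen-2-one | O=c1ccc2c(Br)c(O)c(OCc3ccc(OC)cc3)cc2o1
F2 | step 2 | 5-bromo-6,7-bis[(4-methoxyphenyl)methoxy]-2H-chromen-2-one | O=c1ccc2c(Br)c(OCc3ccc(OC)cc3)c(OCc3ccc(OC)cc3)cc2o1
F3 | step 2 | 6,7-bis[(4-methoxyphenyl)methoxy]-5-({7-[(4-methoxyphenyl)methoxy]-2-oxo-2H-chromen-6-yl}oxy)-2H-chromen-2-one | O=c1ccc2c(Oc3cc4ccc(=O)oc4cc3OCc3ccc(OC)cc3)c(OCc3ccc(OC)cc3)c(OCc3ccc(OC)cc3)cc2o1
F4 | step 1 | 7-hydroxy-6-(prop-2-en-1-yloxy)-2H-chromen-2-one | O=c1ccc2cc(OCC=C)c(O)cc2o1
F5 | step 1 | 7-[(4-methoxyphenyl)methoxy]-6-(prop-2-en-1-yloxy)-2H-chromen-2-one | O=c1ccc2cc(OCC=C)c(OCc3ccc(OC)cc3)cc2o1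
F6 | step 3 | 6-hydroxy-7-methoxy-2H-chromen-2-one | COc1cc2oc(=O)ccc2cc1O
F7 | step 3 | 6,7-dihydroxy-5-[(7-methoxy-2-oxo-2H-chromen-6-yl)oxy]-2H-chromen-2-one | COc1cc2oc(=O)ccc2cc1Oc1c(O)c(O)cc2oc(=O)ccc12
A1 | alternative 1 | 5-bromo-6,7-dimethoxy-2H-chromen-2-one | COc1cc2oc(=O)ccc2c(Br)c1OC
A2 | alternative 1 | 6,7-dimethoxy-5-({7-[(4-methoxyphenyl)methoxy]-2-oxo-2H-chromen-6-yl}oxy)-2H-chromen-2-one | COc1cc2oc(=O)ccc2c(Oc2cc3ccc(=O)oc3cc2OCc2ccc(OC)cc2)c1OC
A3 | alternative 2 | 2-bromo-6-methoxycyclohexa-2,5-diene-1,4-dione | COC1=CC(=O)C=C(Br)C1=O
A4 | alternative 2 | 2-methoxy-6-({7-[(4-methoxyphenyl)methoxy]-2-oxo-2H-chromen-6-yl}oxy)cyclohexa-2,5-diene-1,4-dione | COC1=CC(=O)C=C(Oc2cc3ccc(=O)oc3cc2OCc2ccc(OC)cc2)C1=O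
A5 | alternative 2 | 6-(2,5-dihydroxy-3-methoxyphenoxy)-7-[(4-methoxyphenyl)methoxy]-2H-chromen-2-one | COc1cc(O)cc(Oc2cc3ccc(=O)oc3cc2OCc2ccc(OC)cc2)c1O
A6 | alternative 3 | rac-4-[1-(2,4-dimethoxyphenoxy)ethenyl]-4-hydroxy-3-(propan-2-yloxy)cyclobut-2-en-1-one | C=C(Oc1ccc(OC)cc1OC)C1(O)C(=O)C=C1OC(C)C
A7 | alternative 3 | 2-(2,4-dimethoxyphenoxy)-6-(propan-2-yloxy)benzene-1,4-diol | COc1ccc(Oc2cc(O)cc(OC(C)C)c2O)c(OC)c1
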